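**Retrosynthetic overview**

1. C1=C10 is made last. Ring-closing metathesis of a 2-substituted acrolein onto a terminal vinyl group closes the ten-membered carbocycle onto the γ-lactone, which is present from the first step.
2. C4=C5 comes from an E-selective Wittig reaction of the C5 aldehyde with an α-formyl ylide, then 1,2-reduction to the C15 alcohol. The acrolein comes from α-methylenation of the C14 aldehyde.
3. The C8 ester comes from Mitsunobu inversion of the anti homoallylic alcohol.
4. Key bond C7–C8: the butenolide β-carbon is made nucleophilic (allylindium homoenolate from the hydroxymethyl butenolide, Pd/InI) and adds to 4,4-dimethoxybutanal. This sets C7 and C8 and creates the exo-methylene.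
5. The butenolide (C6 stereocentre) comes from chiral-pool (S)-5-(hydroxymethyl)furan-2(5H)-one by silylation and Baylis–Hillman hydroxymethylation.

Assumption: atoms are labelled with germacrane numbering (C1–C15, lactone oxygen on C6, ester oxygen on C8), and (S)-5-(hydroxymethyl)furan-2(5H)-one, methyl 4,4-dimethoxybutanoate and (pent-4-en-1-yl)triphenylphosphonium bromide are bought.

**Route**

Step 1
Reactants: 1 (S)-5-(hydroxymethyl)furan-2(5H)-one
Product: 2 (S)-5-({[tert-butyl(dimethyl)silyl]oxy}methyl)furan-2(5H)-one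
Conditions: TBSCl, imidazole, DMF, 0 °C to rt
Reagents that add atoms: tert-butyldimethylsilyl chloride, CC(C)(C)[Si](C)(C)Cl
Why: Imidazole-promoted silylation (silyl ether formation) protects the primary C5 hydroxyl for the later coupling, Mitsunobu and oxidation steps, and the C6 stereocentre is not involved.

Step 2
Reactants: 2 (S)-5-({[tert-butyl(dimethyl)silyl]oxy}methyl)furan-2(5H)-one
Product: 3 (S)-5-({[tert-butyl(dimethyl)silyl]oxy}methyl)-3-(hydroxymethyl)furan-2(5H)-one
Conditions: 37% aq. HCHO, imidazole (1 equiv), THF/H2O 1:1, rt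
Reagents that add atoms: formaldehyde, C=O
Why: Morita–Baylis–Hillman hydroxymethylation, in which imidazole adds reversibly to C7, the lactone enolate traps formaldehyde at the α-carbon and elimination restores the butenolide now carrying C13, while the weak base leaves C6–H untouched.

Step 3
Reactants: 4 methyl 4,4-dimethoxybutanoate
Product: 5 4,4-dimethoxybutanal
Conditions: i-Bu2AlH (1.05 equiv), CH2Cl2, −78 °C
Reagents that add atoms: none
Why: Partial ester reduction with one hydride equivalent at low temperature stops at the aluminium hemiacetal, which releases the aldehyde on work-up while the acetal is inert.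

Step 4
Reactants: 3 (S)-5-({[tert-butyl(dimethyl)silyl]oxy}methyl)-3-(hydroxymethyl)furan-2(5H)-one; 5 4,4-dimethoxybutanal
Product: 7 (4R,5S)-5-({[tert-butyl(dimethyl)silyl]oxy}methyl)-4-[(1S)-1-hydroxy-4,4-dimethoxybutyl]-3-methylideneoxolan-2-one, via allylindium hydroxide iodide 6 (not isolated)
Conditions: Pd(PPh3)4 (5 mol%), InI (1.5 equiv), THF, rt
Reagents that add atoms: none
Why: Proposed new method: zerovalent palladium ionises the allylic C–OH bond of 3 (indium salts as Lewis acid) and reductive transmetalation of the 2-acyl-π-allylpalladium with InI gives allylindium 6, in which the butenolide β-carbon C7, normally a Michael acceptor, is the nucleophile (a homoenolate equivalent); 6 adds through C7 to the aldehyde carbon of 5 in a closed six-membered chair transition state on the face anti to the C6 CH2OTBS group (C7 set trans to C6), with the aldehyde chain equatorial and the ring-locked allyl geometry giving the anti (8S) carbinol, while the allylic transposition creates the exo-methylene; the closest known reactions are Pd/InI and Pd/SnCl2 umpolung allylations of aldehydes with allylic alcohols (including 2-(hydroxymethyl)acrylates, which give α-methylene-γ-butyrolactones) and Barbier-type allylations with 3-(bromomethyl)butenolides.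

Step 5
Reactants: 7 (4R,5S)-5-({[tert-butyl(dimethyl)silyl]oxy}methyl)-4-[(1S)-1-hydroxy-4,4-dimethoxybutyl]-3-methylideneoxolan-2-one
Product: 8 (1R)-1-[(2S,3R)-2-({[tert-butyl(dimethyl)silyl]oxy}methyl)-4-methylidene-5-oxooxolan-3-yl]-4,4-dimethoxybutyl 3-methylbutanoate
Conditions: PPh3, DIAD, 3-methylbutanoic acid, toluene, 0 °C to rt (betaine pre-formed)
Reagents that add atoms: 3-methylbutanoic acid, CC(C)CC(=O)O
Why: Mitsunobu esterification proceeds by SN2 inversion, so the anti (8S) carbinol is converted in one operation into the (8R) isovalerate required at C8.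

Step 6
Reactants: 8 (1R)-1-[(2S,3R)-2-({[tert-butyl(dimethyl)silyl]oxy}methyl)-4-methylidene-5-oxooxolan-3-yl]-4,4-dimethoxybutyl 3-methylbutanoate
Product: 9 (1R)-1-[(2S,3R)-2-(hydroxymethyl)-4-methylidene-5-oxooxolan-3-yl]-4,4-dimethoxybutyl 3-methylbutanoate
Conditions: HF·pyridine, pyridine, THF, 0 °C to rt
Reagents that add atoms: none
Why: Fluoride-mediated desilylation cleaves the primary silyl ether, while the acetal, both esters and the α-methylene lactone tolerate the buffered reagent and no stereocentre is touched.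

Step 7
Reactants: 10 (pent-4-en-1-yl)triphenylphosphonium bromide
Product: 12 2-(triphenylphosphoranylidene)hex-5-enal, via pent-4-enylidene ylide 11 (not isolated)
Conditions: KOtBu (1.1 equiv), THF, 0 °C; then HCO2Et, 0 °C to rt
Reagents that add atoms: ethyl formate, CCOC=O
Why: Ylide formylation, in which the non-stabilised ylide 11 is C-acylated by ethyl formate and the released ethoxide removes the now acidic α-proton to give the stabilised α-formyl ylide.

Step 8
Reactants: 9 (1R)-1-[(2S,3R)-2-(hydroxymethyl)-4-methylidene-5-oxooxolan-3-yl]-4,4-dimethoxybutyl 3-methylbutanoate; 12 2-(triphenylphosphoranylidene)hex-5-enal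
Product: 14 (1R)-1-{(2R,3R)-2-[(1E)-2-formylhexa-1,5-dien-1-yl]-4-methylidene-5-oxooxolan-3-yl}-4,4-dimethoxybutyl 3-methylbutanoate, via C5 aldehyde 13 (not isolated)
Conditions: Dess–Martin periodinane, pyridine, CH2Cl2, 0 °C to rt; filter, concentrate; then 12, toluene, 70 °C
Reagents that add atoms: none
Why: Dess–Martin oxidation gives the α-oxy aldehyde without disturbing C6, and the Wittig reaction with the stabilised α-formyl ylide is E-selective (CHO trans to C6, C3 cis to C6), which is the C4=C5 geometry of the target.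

Step 9
Reactants: 14 (1R)-1-{(2R,3R)-2-[(1E)-2-formylhexa-1,5-dien-1-yl]-4-methylidene-5-oxooxolan-3-yl}-4,4-dimethoxybutyl 3-methylbutanoate
Product: 15 (1R)-1-{(2R,3R)-2-[(1E)-2-(hydroxymethyl)hexa-1,5-dien-1-yl]-4-methylidene-5-oxooxolan-3-yl}-4,4-dimethoxybutyl 3-methylbutanoate
Conditions: NaBH4 (0.5 equiv), CeCl3·7H2O, MeOH, −78 °C
Reagents that add atoms: none
Why: Luche reduction delivers hydride 1,2 to the enal far faster at −78 °C than conjugate reduction of the α-methylene lactone, giving the C15 allylic alcohol with the olefin geometry unchanged.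

Step 10
Reactants: 15 (1R)-1-{(2R,3R)-2-[(1E)-2-(hydroxymethyl)hexa-1,5-dien-1-yl]-4-methylidene-5-oxooxolan-3-yl}-4,4-dimethoxybutyl 3-methylbutanoate
Product: 16 (1R)-1-{(2R,3R)-2-[(1E)-2-(hydroxymethyl)hexa-1,5-dien-1-yl]-4-methylidene-5-oxooxolan-3-yl}-4-oxobutyl 3-methylbutanoate
Conditions: 1 M aq. HCl, THF, 0 °C to rt
Reagents that add atoms: water, O
Why: Acid-catalysed acetal hydrolysis unmasks the C14 aldehyde under conditions mild enough for the allylic alcohol, the esters and the lactone.

Step 11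
Reactants: 16 (1R)-1-{(2R,3R)-2-[(1E)-2-(hydroxymethyl)hexa-1,5-dien-1-yl]-4-methylidene-5-oxooxolan-3-yl}-4-oxobutyl 3-methylbutanoate
Product: 17 (1R)-3-formyl-1-{(2R,3R)-2-[(1E)-2-(hydroxymethyl)hexa-1,5-dien-1-yl]-4-methylidene-5-oxooxolan-3-yl}but-3-en-1-yl 3-methylbutanoate
Conditions: 37% aq. HCHO, pyrrolidine (10 mol%), 4-(dimethylamino)benzoic acid (20 mol%), CH2Cl2, 40 °C
Reagents that add atoms: formaldehyde, C=O
Why: Organocatalytic α-methylenation (Mannich condensation then elimination through the enamine of the C14 aldehyde) gives the 2-substituted acrolein, with the amine used catalytically as its carboxylate salt so that reversible aza-Michael addition to the α-methylene lactone does not consume material.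

Step 12
Reactants: 17 (1R)-3-formyl-1-{(2R,3R)-2-[(1E)-2-(hydroxymethyl)hexa-1,5-dien-1-yl]-4-methylidene-5-oxooxolan-3-yl}but-3-en-1-yl 3-methylbutanoate
Product: 18 (3aR,4R,6E,10E,11aR)-6-formyl-10-(hydroxymethyl)-3-methylidene-2-oxo-2,3,3a,4,5,8,9,11a-octahydrocyclodeca[b]furan-4-yl 3-methylbutanoate
Conditions: second-generation Hoveyda–Grubbs catalyst (10 mol%), 1,4-benzoquinone (20 mol%), toluene (1 mM), 80 °C
Reagents that add atoms: none
Why: Ring-closing metathesis loads the catalyst at the terminal vinyl group and closes onto the 2-substituted acrolein with loss of ethene; the trans lactone and the cis C4=C5 olefin pre-organise the chain, the ten-membered ring accepts the new trisubstituted olefin ring-cis (the E-enal, CHO trans to C2), and closure onto the α-methylene lactone would require a strained bridgehead olefin.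

**Compound list**

1 | (S)-5-(hydroxymethyl)furan-2(5H)-one | O=C1C=C[C@@H](CO)O1 | starting material
2 | (S)-5-({[tert-butyl(dimethyl)silyl]oxy}methyl)furan-2(5H)-one | O=C1C=C[C@@H](CO[Si](C)(C)C(C)(C)C)O1 | intermediate
3 | (S)-5-({[tert-butyl(dimethyl)silyl]oxy}methyl)-3-(hydroxymethyl)furan-2(5H)-one | O=C1C(CO)=C[C@@H](CO[Si](C)(C)C(C)(C)C)O1 | intermediate
4 | methyl 4,4-dimethoxybutanoate | COC(=O)CCC(OC)OC | starting material
5 | 4,4-dimethoxybutanal | O=CCCC(OC)OC | intermediate
6 | {[(5S)-5-({[tert-butyl(dimethyl)silyl]oxy}methyl)-2-oxo-2,5-dihydrofuran-3-yl]methyl}indium hydroxide iodide (allyl species of trivalent indium, not isolated) | O=C1C(C[In](O)I)=C[C@@H](CO[Si](C)(C)C(C)(C)C)O1 | intermediate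
7 | (4R,5S)-5-({[tert-butyl(dimethyl)silyl]oxy}methyl)-4-[(1S)-1-hydroxy-4,4-dimethoxybutyl]-3-methylideneoxolan-2-one (C6, C7 trans; C8 epimeric to the target) | C=C1C(=O)O[C@H](CO[Si](C)(C)C(C)(C)C)[C@H]1[C@@H](O)CCC(OC)OC | intermediate
8 | (1R)-1-[(2S,3R)-2-({[tert-butyl(dimethyl)silyl]oxy}methyl)-4-methylidene-5-oxooxolan-3-yl]-4,4-dimethoxybutyl 3-methylbutanoate | C=C1C(=O)O[C@H](CO[Si](C)(C)C(C)(C)C)[C@H]1[C@H](OC(=O)CC(C)C)CCC(OC)OC | intermediate
9 | (1R)-1-[(2S,3R)-2-(hydroxymethyl)-4-methylidene-5-oxooxolan-3-yl]-4,4-dimethoxybutyl 3-methylbutanoate | C=C1C(=O)O[C@H](CO)[C@H]1[C@H](OC(=O)CC(C)C)CCC(OC)OC | intermediate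
10 | (pent-4-en-1-yl)triphenylphosphonium bromide | C=CCCC[P+](c1ccccc1)(c1ccccc1)c1ccccc1.[Br-] | starting material
11 | (pent-4-en-1-ylidene)triphenylphosphorane (not isolated) | C=CCCC=P(c1ccccc1)(c1ccccc1)c1ccccc1 | intermediate
12 | 2-(triphenylphosphoranylidene)hex-5-enal | O=CC(CCC=C)=P(c1ccccc1)(c1ccccc1)c1ccccc1 | intermediate
13 | (1R)-1-[(2S,3R)-2-formyl-4-methylidene-5-oxooxolan-3-yl]-4,4-dimethoxybutyl 3-methylbutanoate (not isolated) | C=C1C(=O)O[C@H](C=O)[C@H]1[C@H](OC(=O)CC(C)C)CCC(OC)OC | intermediate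
14 | (1R)-1-{(2R,3R)-2-[(1E)-2-formylhexa-1,5-dien-1-yl]-4-methylidene-5-oxooxolan-3-yl}-4,4-dimethoxybutyl 3-methylbutanoate | C=C1C(=O)O[C@H](/C=C(/C=O)CCC=C)[C@H]1[C@H](OC(=O)CC(C)C)CCC(OC)OC | intermediate
15 | (1R)-1-{(2R,3R)-2-[(1E)-2-(hydroxymethyl)hexa-1,5-dien-1-yl]-4-methylidene-5-oxooxolan-3-yl}-4,4-dimethoxybutyl 3-methylbutanoate | C=C1C(=O)O[C@H](/C=C(/CO)CCC=C)[C@H]1[C@H](OC(=O)CC(C)C)CCC(OC)OC | intermediate
16 | (1R)-1-{(2R,3R)-2-[(1E)-2-(hydroxymethyl)hexa-1,5-dien-1-yl]-4-methylidene-5-oxooxolan-3-yl}-4-oxobutyl 3-methylbutanoate | C=C1C(=O)O[C@H](/C=C(/CO)CCC=C)[C@H]1[C@H](OC(=O)CC(C)C)CCC=O | intermediate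
17 | (1R)-3-formyl-1-{(2R,3R)-2-[(1E)-2-(hydroxymethyl)hexa-1,5-dien-1-yl]-4-methylidene-5-oxooxolan-3-yl}but-3-en-1-yl 3-methylbutanoate | C=C1C(=O)O[C@H](/C=C(/CO)CCC=C)[C@H]1[C@H](OC(=O)CC(C)C)CC(=C)C=O | intermediate
18 | (3aR,4R,6E,10E,11aR)-6-formyl-10-(hydroxymethyl)-3-methylidene-2-oxo-2,3,3a,4,5,8,9,11a-octahydrocyclodeca[b]furan-4-yl 3-methylbutanoate (CNP0345200.3; 6R,7R,8R in germacrane numbering, both ring olefins ring-cis) | C=C1C(=O)O[C@@H]2/C=C(/CO)CC/C=C(/C=O)C[C@@H](OC(=O)CC(C)C)[C@@H]12 | target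

**Step count and risks**

Total step count: 12. Longest linear sequence: 10 (steps 1, 2, 4, 5, 6, 8, 9, 10, 11, 12).

The three steps most likely to fail:

Step 2. A Baylis–Hillman reaction on a γ-substituted butenolide can stall or give Rauhut–Currier dimers. The fallback sets out from 2 and comes back at 3. α-Iodination of 2 (I2, pyridine, CH2Cl2) gives (S)-5-({[tert-butyl(dimethyl)silyl]oxy}methyl)-3-iodofuran-2(5H)-one F1. Stille coupling of F1 with (tributylstannyl)methanol (Pd(PPh3)4, dioxane, 80 °C) then gives 3, so the C11–C13 bond is made by cross-coupling and not by nucleophilic catalysis.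

Step 4. Ionisation of the free allylic alcohol by zerovalent palladium may be slow, the indium alkoxide may translactonise, and the diastereomer ratio at C8 may erode. The fallback sets out from 3 and comes back at 7. Appel bromination (CBr4, PPh3, CH2Cl2, 0 °C) gives (S)-3-(bromomethyl)-5-({[tert-butyl(dimethyl)silyl]oxy}methyl)furan-2(5H)-one F2. Stoichiometric CrCl2 in THF (Nozaki–Hiyama-type Barbier allylation, no palladium) then couples F2 with 5 through the same closed transition state to the same anti alcohol 7.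

Step 12. The electron-poor, hindered acrolein may be too sluggish a partner for closure of a strained ten-membered ring, so oligomers may dominate. The fallback sets out from 17 and comes back at 18.
- Silylation of the C15 hydroxyl (TBSCl, imidazole, CH2Cl2) gives the C15 silyl ether of 17 F3.
- Luche reduction (NaBH4, CeCl3·7H2O, MeOH, −78 °C) converts the acrolein into the 2-substituted allylic alcohol F4.
- Ring-closing metathesis of this hydroxyl-activated, electron-neutral 1,1-disubstituted olefin (same catalyst, toluene, 80 °C) gives the macrocyclic C14 alcohol F5.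
- MnO2 (CH2Cl2, rt) oxidises the C14 alcohol to the silylated enal F6.
- HF·pyridine removes the silyl group to give 18.

Further compounds
F1 | step 2 | (S)-5-({[tert-butyl(dimethyl)silyl]oxy}methyl)-3-iodofuran-2(5H)-one | O=C1C(I)=C[C@@H](CO[Si](C)(C)C(C)(C)C)O1
F2 | step 4 | (S)-3-(bromomethyl)-5-({[tert-butyl(dimethyl)silyl]oxy}methyl)furan-2(5H)-one | O=C1C(CBr)=C[C@@H](CO[Si](C)(C)C(C)(C)C)O1
F3 | step 12 | (1R)-1-{(2R,3R)-2-[(1E)-2-({[tert-butyl(dimethyl)silyl]oxy}methyl)hexa-1,5-dien-1-yl]-4-methylidene-5-oxooxolan-3-yl}-3-formylbut-3-en-1-yl 3-methylbutanoate | C=C1C(=O)O[C@H](/C=C(/CO[Si](C)(C)C(C)(C)C)CCC=C)[C@H]1[C@H](OC(=O)CC(C)C)CC(=C)C=O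
F4 | step 12 | (1R)-1-{(2R,3R)-2-[(1E)-2-({[tert-butyl(dimethyl)silyl]oxy}methyl)hexa-1,5-dien-1-yl]-4-methylidene-5-oxooxolan-3-yl}-3-(hydroxymethyl)but-3-en-1-yl 3-methylbutanoate | C=C1C(=O)O[C@H](/C=C(/CO[Si](C)(C)C(C)(C)C)CCC=C)[C@H]1[C@H](OC(=O)CC(C)C)CC(=C)CO
F5 | step 12 | (3aR,4R,6E,10E,11aR)-10-({[tert-butyl(dimethyl)silyl]oxy}methyl)-6-(hydroxymethyl)-3-methylidene-2-oxo-2,3,3a,4,5,8,9,11a-octahydrocyclodeca[b]furan-4-yl 3-methylbutanoate | C=C1C(=O)O[C@@H]2/C=C(/CO[Si](C)(C)C(C)(C)C)CC/C=C(/CO)C[C@@H](OC(=O)CC(C)C)[C@@H]12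
F6 | step 12 | (3aR,4R,6E,10E,11aR)-10-({[tert-butyl(dimethyl)silyl]oxy}methyl)-6-formyl-3-methylidene-2-oxo-2,3,3a,4,5,8,9,11a-octahydrocyclodeca[b]furan-4-yl 3-methylbutanoate | C=C1C(=O)O[C@@H]2/C=C(/CO[Si](C)(C)C(C)(C)C)CC/C=C(/C=O)C[C@@H](OC(=O)CC(C)C)[C@@H]12
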